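Each new flask holds 0.25 M of substrate and 1.00 equiv of reagent. Grey, teal and blue differ in temperature, and I want the target in each at 1.5 h.

| flask | substrate | reagent | temperature | remark | time |
|---|---|---|---|---|---|
| beta | 0.25 M | 0.50 equiv | 90 °C | run made earlier |  |
| gamma | 0.25 M | 0.75 equiv | 110 °C | run made earlier |  |
| grey | 0.25 M | 1.00 equiv | 125 °C |  | 1.5 h |
| teal | 0.25 M | 1.00 equiv | 110 °C |  | 1.5 h |
| blue | 0.25 M | 1.00 equiv | 95 °C |  | 1.5 h |

- beta (time / h: target / %): 2.00: 0; 4.00: 0; 6.00: 0.8; 8.00: 3.6; 12.0: 5.1
- gamma (time / h: target / %): 0.333: 2.3; 0.833: 3.4; 2.00: 10.4; 3.00: 14.7; 4.00: 19.5

(each reading ± 1 percentage point)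

- which flask leads in amount of target, in percent of the substrate charged ("all alike" within 1.5 percentage points) (grey / teal / blue / all alike)
- how much target is there at the end, in percent of the substrate charged: grey
- how much target is there at the end, in percent of the substrate charged: teal
- how much target is there at the end, in percent of the substrate charged: blue

- in percentages every species weighs as the substrate in it: one homo dimer counts as two
- the analysis behind the earlier runs scatters by 1 percentage point, standard deviation
- candidate steps: substrate + reagent <-> intermediate; intermediate <-> target + released group; 2 substrate -> homo dimer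

Two readings seem not to go together. At 4.00 h the beta run, at 90 °C, shows 0% of target, while the gamma run, at 110 °C, shows 19.5% at that same time, with 1.50 times the reagent. A zero taken at face value cannot be scaled into that by any factor, but each reading scatters by 1 percentage point, and beta does climb later, gaining 4.3 points from 6.00 h to 12.0 h. Its line, 0.00717 /h of the charge per hour, meets zero near 4.88 h, but both ends of that line carry the same scatter, so this crossing is a rough reading. So the zero in beta may be a small amount of target hidden in the scatter, perhaps after a short delay, an induction period, and these readings do not tell the two apart.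

Gamma gains 0.0455 /h of the charge per hour from 2.00 h to 4.00 h. Run back, that line gives 5.09% at 0.833 h, where the reading is 3.4%, a gap of 1.7 points, and it stands at 1.30% at the start, above zero, so the gamma readings show no clear delay.

Scaling gamma's gain by the reagent, on my assumption that the two go in proportion, gives 0.0607 /h. This is the hourly gain at one equivalent: the fraction of the charged substrate becoming target per hour at 110 °C. A constant rate integrates to target equals this gain times the time, so I reckon teal at 9.10%. Beta scaled the same way gives 0.0143 /h, a reading 4.24 times lower across its temperature gap to gamma. So grey, hotter than teal, should lead, and blue, cooler, should trail.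

The forecast gives grey first, with grey 25%, teal 9.5% and blue 1.5%, and says “Grey leads, though the extrapolation is uncertain”. The flasks give grey 32.7%, ahead of teal 9.76% and blue 1.23%.

    substrate + reagent ⇌ intermediate (K = 65.0 /M, k = 0.0450 /M/min, Ea = 103 kJ/mol, ΔH = 23.0 kJ/mol)
    intermediate ⇌ target + released group (K = 10.0 M, k = 0.00720 /min, Ea = 114 kJ/mol, ΔH = −40.0 kJ/mol)
    2 substrate → homo dimer (k = 0.0870 /M/min, Ea = 81.0 kJ/mol)
    (constants at 110 °C)

Teal holds 9.76% of target against my 9.10%, and at that time it also has 17.8% intermediate, 12.6% substrate and 59.8% homo dimer. The neighbour is the same teal flask read at 4.0 h, where the hourly gain at one equivalent times that time gives 24.3%. In that flask the intermediate is down to 9.39%, the substrate stands at 3.29%, and the target is 24.4%.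

Readings and results are simulated on assumed constants, noise included.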